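**Retrosynthetic overview**
1. The 19-membered ansa-lactam is closed last at the N–C20(aryl) bond by a light-driven Ni-catalysed intramolecular N-arylation of a primary 2-methyl-2-enamide with an aryl bromide; the C7 carbamate and global deprotection follow.
2. C7–C8 is cut to a C8 alkenylzinc (from hydrozirconation of a C8≡C9 methyl alkyne, giving the E-C8=C9 alkene) and a C1–C7 α-methoxy aldehyde; chelation sets C7.
3. West half (C8–C15 plus arene): C10/C11 come from (Z)-crotylboration of a C11 α-methoxy aldehyde; C14 comes from trans-benzylation of an L-glutamic-acid-derived γ-lactone whose C=O becomes the C14 methyl; C12 is the lactone stereocentre.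
4. East half (C1–C7): the same lactone, opened by one-pot DIBAL/Wittig and O-methylated; C6 is the lactone stereocentre.
5. Rings: the arene is bought, the lactone ring is opened early, and the macrocycle is the only ring formed.

Assumption: chain atoms carry geldanamycin numbers (C1 amide C=O to C15 benzylic CH2; arene C16–C21, OH on C17, N on C20), and lactone 4 is bought as such (made from L-glutamic acid).

**Route**

Step 1
Reactants: 1 5-bromo-2-hydroxybenzyl alcohol
Product: 2 [5-bromo-2-(methoxymethoxy)phenyl]methanol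
Conditions: MOMCl, K2CO3, acetone, 0 °C → rt
Reagents that add atoms: chloromethyl methyl ether COCCl
Why: Phenol-selective Williamson O-alkylation (phenol far more acidic than the benzylic OH) installs a MOM ether that survives all later basic and organometallic steps.

Step 2
Reactants: 2 [5-bromo-2-(methoxymethoxy)phenyl]methanol
Product: 3 4-bromo-2-(bromomethyl)-1-(methoxymethoxy)benzene
Conditions: CBr4, PPh3, CH2Cl2, 0 °C
Reagents that add atoms: carbon tetrabromide BrC(Br)(Br)Br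
Why: Appel bromination of the benzylic alcohol under neutral conditions that leave the MOM acetal intact.

Step 3
Reactants: 4 (S)-5-[(trityloxy)methyl]dihydrofuran-2(3H)-one; 3 4-bromo-2-(bromomethyl)-1-(methoxymethoxy)benzene
Product: 6 (3R,5S)-3-[5-bromo-2-(methoxymethoxy)benzyl]-5-[(trityloxy)methyl]dihydrofuran-2(3H)-one, via lithium enolate 5 (not isolated)
Conditions: LDA, THF, −78 °C; then 3, −78 → −40 °C
Reagents that add atoms: none
Why: Lactone enolate alkylation occurs anti to the bulky C5 trityloxymethyl group (1,3-induction on the ring, trans expected >15:1), which sets C14 from the bought C12 centre.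

Step 4
Reactants: 6 (3R,5S)-3-[5-bromo-2-(methoxymethoxy)benzyl]-5-[(trityloxy)methyl]dihydrofuran-2(3H)-one
Product: 7 (3R,5S)-3-[5-bromo-2-(methoxymethoxy)benzyl]-5-[(trityloxy)methyl]tetrahydrofuran-2-ol (anomer mixture)
Conditions: DIBAL-H, CH2Cl2, −78 °C
Reagents that add atoms: none
Why: DIBAL-H half-reduction of a lactone stops at the lactol because the tetrahedral aluminate is stable at −78 °C.

Step 5
Reactants: 7 (3R,5S)-3-[5-bromo-2-(methoxymethoxy)benzyl]-5-[(trityloxy)methyl]tetrahydrofuran-2-ol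
Product: 9 (2S,4R)-5-[5-bromo-2-(methoxymethoxy)phenyl]-4-methyl-1-(trityloxy)pentan-2-ol, via tosylhydrazone 8 (not isolated)
Conditions: TsNHNH2, EtOH, rt; then catecholborane, CHCl3, 0 °C; then NaOAc·3H2O, reflux
Reagents that add atoms: none
Why: Caglioti/Kabalka tosylhydrazone reduction turns the masked aldehyde (former lactone carbonyl) into the C14 methyl group under near-neutral conditions that leave C14, ArBr, MOM and trityl untouched.

Step 6
Reactants: 9 (2S,4R)-5-[5-bromo-2-(methoxymethoxy)phenyl]-4-methyl-1-(trityloxy)pentan-2-ol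
Product: 10 4-bromo-2-[(2R,4S)-4-methoxy-2-methyl-5-(trityloxy)pentyl]-1-(methoxymethoxy)benzene
Conditions: NaH, MeI, THF/DMF, 0 °C → rt
Reagents that add atoms: iodomethane CI
Why: Williamson methylation of the C12 alkoxide; no base-sensitive group is present at this stage.

Step 7
Reactants: 10 4-bromo-2-[(2R,4S)-4-methoxy-2-methyl-5-(trityloxy)pentyl]-1-(methoxymethoxy)benzene
Product: 11 (2S,4R)-5-[5-bromo-2-(methoxymethoxy)phenyl]-2-methoxy-4-methylpentan-1-ol
Conditions: TsOH·H2O (5 mol%), MeOH/CH2Cl2, 0 °C → rt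
Reagents that add atoms: none
Why: Acid-catalysed solvolysis of the trityl ether (via the trityl cation) is much faster than cleavage of the aryl MOM acetal.

Step 8
Reactants: 11 (2S,4R)-5-[5-bromo-2-(methoxymethoxy)phenyl]-2-methoxy-4-methylpentan-1-ol
Product: 12 (2S,4R)-5-[5-bromo-2-(methoxymethoxy)phenyl]-2-methoxy-4-methylpentanal
Conditions: Dess–Martin periodinane, CH2Cl2, 0 °C → rt
Reagents that add atoms: none
Why: Dess–Martin oxidation gives the α-methoxy aldehyde under non-basic conditions, so C12 is not epimerised.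

Step 9
Reactants: 12 (2S,4R)-5-[5-bromo-2-(methoxymethoxy)phenyl]-2-methoxy-4-methylpentanal; 13 (Z)-crotylboronic acid pinacol ester
Product: 15 (3S,4R,5S,7R)-8-[5-bromo-2-(methoxymethoxy)phenyl]-5-methoxy-3,7-dimethyloct-1-en-4-ol, via O-Bpin borate ester 14 (not isolated)
Conditions: 4 Å MS, toluene, −78 °C → rt, 48 h; then 1 M aq. NaOH
Reagents that add atoms: none
Why: Hoffmann–Roush crotylboration through a closed chair transition state: the Z-crotyl geometry gives 10,11-syn, and Felkin–Anh/Cornforth attack anti to the α-methoxy group gives 11,12-anti (substrate control from C12, expected about 6–10:1).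

Step 10
Reactants: 15 (3S,4R,5S,7R)-8-[5-bromo-2-(methoxymethoxy)phenyl]-5-methoxy-3,7-dimethyloct-1-en-4-ol
Product: 16 {[(3S,4R,5S,7R)-8-[5-bromo-2-(methoxymethoxy)phenyl]-5-methoxy-3,7-dimethyloct-1-en-4-yl]oxy}triethylsilane
Conditions: TESCl, imidazole, DMAP (cat.), DMF, rt
Reagents that add atoms: chlorotriethylsilane CC[Si](Cl)(CC)CC
Why: Silylation protects C11–OH through the alkyne, zinc and aluminium steps and leaves C7–OH as the only free hydroxyl for carbamoylation later.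

Step 11
Reactants: 16 {[(3S,4R,5S,7R)-8-[5-bromo-2-(methoxymethoxy)phenyl]-5-methoxy-3,7-dimethyloct-1-en-4-yl]oxy}triethylsilane
Product: 18 (2R,3R,4S,6R)-7-[5-bromo-2-(methoxymethoxy)phenyl]-4-methoxy-2,6-dimethyl-3-[(triethylsilyl)oxy]heptanal, via secondary ozonide 17 (not isolated)
Conditions: O3, CH2Cl2, −78 °C; then PPh3, −78 °C → rt
Reagents that add atoms: ozone [O-][O+]=O
Why: Ozonolysis of the terminal alkene with reductive work-up gives the C9 aldehyde; the bromoarene reacts far more slowly than the alkene at −78 °C.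

Step 12
Reactants: 18 (2R,3R,4S,6R)-7-[5-bromo-2-(methoxymethoxy)phenyl]-4-methoxy-2,6-dimethyl-3-[(triethylsilyl)oxy]heptanal
Product: 19 {[(3S,4R,5S,7R)-8-[5-bromo-2-(methoxymethoxy)phenyl]-5-methoxy-3,7-dimethyloct-1-yn-4-yl]oxy}triethylsilane
Conditions: dimethyl (1-diazo-2-oxopropyl)phosphonate, K2CO3, MeOH, 0 °C → rt
Reagents that add atoms: dimethyl (1-diazo-2-oxopropyl)phosphonate CC(=O)C(=[N+]=[N-])P(=O)(OC)OC
Why: Ohira–Bestmann (Seyferth–Gilbert) homologation gives the terminal alkyne under mild carbonate conditions that normally preserve an α-methyl stereocentre (C10).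

Step 13
Reactants: 19 {[(3S,4R,5S,7R)-8-[5-bromo-2-(methoxymethoxy)phenyl]-5-methoxy-3,7-dimethyloct-1-yn-4-yl]oxy}triethylsilane
Product: 21 {[(4S,5R,6S,8R)-9-[5-bromo-2-(methoxymethoxy)phenyl]-6-methoxy-4,8-dimethylnon-2-yn-5-yl]oxy}triethylsilane, via lithium acetylide 20 (not isolated)
Conditions: LDA, THF, −78 °C; then MeI, DMPU, −78 °C → rt
Reagents that add atoms: iodomethane CI
Why: Acetylide formation and SN2 methylation install the future C8 methyl; an amide base is used so that no Br/Li exchange occurs on the arene.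

Step 14
Reactants: 4 (S)-5-[(trityloxy)methyl]dihydrofuran-2(3H)-one; 22 ethyl 2-(triphenylphosphoranylidene)propanoate
Product: 24 ethyl (S,E)-6-hydroxy-2-methyl-7-(trityloxy)hept-2-enoate, via lactol 23 (not isolated)
Conditions: DIBAL-H, toluene, −78 °C; MeOH; then 22, −78 → 60 °C (one pot)
Reagents that add atoms: none
Why: One-pot DIBAL half-reduction/Wittig olefination: the stabilised ylide traps the open hydroxy-aldehyde form of the lactol and gives the (E)-2-methyl enoate (C2=C3); C6 is the lactone stereocentre.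

Step 15
Reactants: 24 ethyl (S,E)-6-hydroxy-2-methyl-7-(trityloxy)hept-2-enoate
Product: 25 ethyl (S,E)-6-methoxy-2-methyl-7-(trityloxy)hept-2-enoate
Conditions: Me3OBF4, 1,8-bis(dimethylamino)naphthalene, 4 Å MS, CH2Cl2, rt
Reagents that add atoms: trimethyloxonium tetrafluoroborate C[O+](C)C.F[B-](F)(F)F
Why: Meerwein methylation under non-basic conditions avoids oxa-Michael ring closure of the hydroxy enoate that an alkoxide would trigger.

Step 16
Reactants: 25 ethyl (S,E)-6-methoxy-2-methyl-7-(trityloxy)hept-2-enoate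
Product: 26 ethyl (S,E)-7-hydroxy-6-methoxy-2-methylhept-2-enoate
Conditions: TsOH·H2O (5 mol%), EtOH/CH2Cl2, rt
Reagents that add atoms: none
Why: Acid-catalysed trityl solvolysis; ethanol as co-solvent avoids transesterification of the ethyl ester.

Step 17
Reactants: 26 ethyl (S,E)-7-hydroxy-6-methoxy-2-methylhept-2-enoate
Product: 27 ethyl (S,E)-6-methoxy-2-methyl-7-oxohept-2-enoate
Conditions: Dess–Martin periodinane, CH2Cl2, 0 °C → rt
Reagents that add atoms: none
Why: Dess–Martin oxidation to the α-methoxy aldehyde without epimerising C6; the aldehyde is used directly.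

Step 18
Reactants: 21 {[(4S,5R,6S,8R)-9-[5-bromo-2-(methoxymethoxy)phenyl]-6-methoxy-4,8-dimethylnon-2-yn-5-yl]oxy}triethylsilane; 27 ethyl (S,E)-6-methoxy-2-methyl-7-oxohept-2-enoate
Product: 30 ethyl (2E,6S,7S,8E,10S,11R,12S,14R)-15-[5-bromo-2-(methoxymethoxy)phenyl]-7-hydroxy-6,12-dimethoxy-2,8,10,14-tetramethyl-11-[(triethylsilyl)oxy]pentadeca-2,8-dienoate, via alkenylzirconocene 28 (not isolated), via alkenylzinc 29 (not isolated)
Conditions: Cp2Zr(H)Cl, CH2Cl2, rt; Me2Zn, toluene, −65 °C; then 27, −40 → 0 °C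
Reagents that add atoms: none
Why: Wipf hydrozirconation/Zr-to-Zn transmetalation/aldehyde addition: syn-hydrozirconation puts Zr on the less hindered C8 (E-trisubstituted alkene), and Cram-chelate addition (Zn bridging C7=O and C6–OMe) sets C7 syn to C6.

Step 19
Reactants: 30 ethyl (2E,6S,7S,8E,10S,11R,12S,14R)-15-[5-bromo-2-(methoxymethoxy)phenyl]-7-hydroxy-6,12-dimethoxy-2,8,10,14-tetramethyl-11-[(triethylsilyl)oxy]pentadeca-2,8-dienoate
Product: 31 (2E,6S,7S,8E,10S,11R,12S,14R)-15-[5-bromo-2-(methoxymethoxy)phenyl]-7-hydroxy-6,12-dimethoxy-2,8,10,14-tetramethyl-11-[(triethylsilyl)oxy]pentadeca-2,8-dienamide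
Conditions: Me3Al, NH4Cl, toluene, 0 → 50 °C
Reagents that add atoms: ammonium chloride [NH4+].[Cl-]
Why: Weinreb aminolysis with an aluminium amide made in situ converts the hindered 2-methyl enoate into the primary amide without conjugate addition.

Step 20
Reactants: 31 (2E,6S,7S,8E,10S,11R,12S,14R)-15-[5-bromo-2-(methoxymethoxy)phenyl]-7-hydroxy-6,12-dimethoxy-2,8,10,14-tetramethyl-11-[(triethylsilyl)oxy]pentadeca-2,8-dienamide
Product: 32 19-membered ansa-lactam (2E,8E,6S,7S,10S,11R,12S,14R): target skeleton with free 7-OH, 11-O-triethylsilyl and 17-O-methoxymethyl, N–C20 bond closed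
Conditions: NiBr2·glyme (15 mol%), dtbbpy (15 mol%), 4CzIPN (3 mol%), BTMG (2.5 equiv), DMAc (2 mM), 450 nm LEDs, 35 °C, Ar
Reagents that add atoms: none
Why: Proposed new method: a light-driven Ni-catalysed ring-closing N-arylation of a primary α,β-unsaturated carboxamide by a pendant electron-rich aryl bromide (19-membered meta-ansa lactam) – photoreduced Ni(0)/Ni(I) adds oxidatively to C20–Br, the guanidine base delivers the N-bound amidate to nickel, and the excited photocatalyst (energy transfer or oxidation to Ni(III)) triggers the otherwise slow C–N reductive elimination, with 2 mM dilution favouring cyclisation over oligomerisation and the photocatalyst triplet energy (about 60 kcal/mol) too low to isomerise the enamide; the closest known reaction types are intermolecular Ni/photoredox N-arylation of sulfonamides, carbamates and amides and thermal Cu(I)/diamine Goldberg closure of anilide bonds; no stereocentre is touched.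

Step 21
Reactants: 32 19-membered ansa-lactam with free 7-OH, 11-O-triethylsilyl and 17-O-methoxymethyl
Product: 34 7-O-carbamoyl ansa-lactam (11-O-triethylsilyl, 17-O-methoxymethyl derivative of the target), via N-trichloroacetyl carbamate 33 (not isolated)
Conditions: Cl3CC(O)NCO, CH2Cl2, −20 °C; then K2CO3, MeOH, 0 °C → rt
Reagents that add atoms: trichloroacetyl isocyanate O=C=NC(=O)C(Cl)(Cl)Cl
Why: Kočovský carbamoylation: the acyl isocyanate adds to the only free hydroxyl (C7) and mild methanolysis removes the trichloroacetyl group.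

Step 22
Reactants: 34 7-O-carbamoyl ansa-lactam (11-O-triethylsilyl, 17-O-methoxymethyl)
Product: 35 target CNP0544610.1 (6S,7S,10S,11R,12S,14R; 2E,8E)
Conditions: HCl (2 M in MeOH)/THF 1:1, 0 °C → rt
Reagents that add atoms: none
Why: Acid-catalysed methanolysis cleaves the TES ether and the aryl MOM acetal in one operation; the carbamate, methyl ethers and anilide are stable to it.

**Compound list**
1 | 5-bromo-2-hydroxybenzyl alcohol | OCc1cc(Br)ccc1O | starting material
2 | [5-bromo-2-(methoxymethoxy)phenyl]methanol | OCc1cc(Br)ccc1OCOC | intermediate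
3 | 4-bromo-2-(bromomethyl)-1-(methoxymethoxy)benzene | BrCc1cc(Br)ccc1OCOC | intermediate
4 | (S)-5-[(trityloxy)methyl]dihydrofuran-2(3H)-one | O=C1CC[C@@H](COC(c2ccccc2)(c2ccccc2)c2ccccc2)O1 | starting material
5 | lithium enolate of 4 (not isolated) | [Li]OC1=CC[C@@H](COC(c2ccccc2)(c2ccccc2)c2ccccc2)O1 | intermediate
6 | (3R,5S)-3-[5-bromo-2-(methoxymethoxy)benzyl]-5-[(trityloxy)methyl]dihydrofuran-2(3H)-one (3,5-trans) | O=C1[C@H](Cc2cc(Br)ccc2OCOC)C[C@@H](COC(c2ccccc2)(c2ccccc2)c2ccccc2)O1 | intermediate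
7 | (3R,5S)-3-[5-bromo-2-(methoxymethoxy)benzyl]-5-[(trityloxy)methyl]tetrahydrofuran-2-ol (lactol, C2 anomers) | OC1[C@H](Cc2cc(Br)ccc2OCOC)C[C@@H](COC(c2ccccc2)(c2ccccc2)c2ccccc2)O1 | intermediate
8 | N'-[(2R,4S)-2-[5-bromo-2-(methoxymethoxy)benzyl]-4-hydroxy-5-(trityloxy)pentylidene]-4-methylbenzenesulfonohydrazide (not isolated) | Cc1ccc(cc1)S(=O)(=O)NN=C[C@H](Cc1cc(Br)ccc1OCOC)C[C@H](O)COC(c1ccccc1)(c1ccccc1)c1ccccc1 | intermediate
9 | (2S,4R)-5-[5-bromo-2-(methoxymethoxy)phenyl]-4-methyl-1-(trityloxy)pentan-2-ol | C(c1ccccc1)(c1ccccc1)(c1ccccc1)OC[C@@H](O)C[C@H](C)Cc1cc(Br)ccc1OCOC | intermediate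
10 | 4-bromo-2-[(2R,4S)-4-methoxy-2-methyl-5-(trityloxy)pentyl]-1-(methoxymethoxy)benzene | C(c1ccccc1)(c1ccccc1)(c1ccccc1)OC[C@@H](OC)C[C@H](C)Cc1cc(Br)ccc1OCOC | intermediate
11 | (2S,4R)-5-[5-bromo-2-(methoxymethoxy)phenyl]-2-methoxy-4-methylpentan-1-ol | OC[C@@H](OC)C[C@H](C)Cc1cc(Br)ccc1OCOC | intermediate
12 | (2S,4R)-5-[5-bromo-2-(methoxymethoxy)phenyl]-2-methoxy-4-methylpentanal | O=C[C@@H](OC)C[C@H](C)Cc1cc(Br)ccc1OCOC | intermediate
13 | (Z)-crotylboronic acid pinacol ester | C/C=C\CB1OC(C)(C)C(C)(C)O1 | starting material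
14 | O-pinacolboryl ether of 15 (not isolated) | C=C[C@H](C)[C@@H](OB1OC(C)(C)C(C)(C)O1)[C@@H](OC)C[C@H](C)Cc1cc(Br)ccc1OCOC | intermediate
15 | (3S,4R,5S,7R)-8-[5-bromo-2-(methoxymethoxy)phenyl]-5-methoxy-3,7-dimethyloct-1-en-4-ol | C=C[C@H](C)[C@@H](O)[C@@H](OC)C[C@H](C)Cc1cc(Br)ccc1OCOC | intermediate
16 | {[(3S,4R,5S,7R)-8-[5-bromo-2-(methoxymethoxy)phenyl]-5-methoxy-3,7-dimethyloct-1-en-4-yl]oxy}triethylsilane | C=C[C@H](C)[C@@H](O[Si](CC)(CC)CC)[C@@H](OC)C[C@H](C)Cc1cc(Br)ccc1OCOC | intermediate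
17 | secondary ozonide (1,2,4-trioxolane) of 16 (not isolated) | C1OC(OO1)[C@H](C)[C@@H](O[Si](CC)(CC)CC)[C@@H](OC)C[C@H](C)Cc1cc(Br)ccc1OCOC | intermediate
18 | (2R,3R,4S,6R)-7-[5-bromo-2-(methoxymethoxy)phenyl]-4-methoxy-2,6-dimethyl-3-[(triethylsilyl)oxy]heptanal | O=C[C@H](C)[C@@H](O[Si](CC)(CC)CC)[C@@H](OC)C[C@H](C)Cc1cc(Br)ccc1OCOC | intermediate
19 | {[(3S,4R,5S,7R)-8-[5-bromo-2-(methoxymethoxy)phenyl]-5-methoxy-3,7-dimethyloct-1-yn-4-yl]oxy}triethylsilane | C#C[C@H](C)[C@@H](O[Si](CC)(CC)CC)[C@@H](OC)C[C@H](C)Cc1cc(Br)ccc1OCOC | intermediate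
20 | lithium acetylide of 19 (not isolated) | [Li]C#C[C@H](C)[C@@H](O[Si](CC)(CC)CC)[C@@H](OC)C[C@H](C)Cc1cc(Br)ccc1OCOC | intermediate
21 | {[(4S,5R,6S,8R)-9-[5-bromo-2-(methoxymethoxy)phenyl]-6-methoxy-4,8-dimethylnon-2-yn-5-yl]oxy}triethylsilane | CC#C[C@H](C)[C@@H](O[Si](CC)(CC)CC)[C@@H](OC)C[C@H](C)Cc1cc(Br)ccc1OCOC | intermediate
22 | ethyl 2-(triphenylphosphoranylidene)propanoate | CCOC(=O)C(C)=P(c1ccccc1)(c1ccccc1)c1ccccc1 | starting material
23 | (5S)-5-[(trityloxy)methyl]tetrahydrofuran-2-ol (lactol, not isolated) | OC1CC[C@@H](COC(c2ccccc2)(c2ccccc2)c2ccccc2)O1 | intermediate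
24 | ethyl (S,E)-6-hydroxy-2-methyl-7-(trityloxy)hept-2-enoate | CCOC(=O)/C(C)=C/CC[C@H](O)COC(c1ccccc1)(c1ccccc1)c1ccccc1 | intermediate
25 | ethyl (S,E)-6-methoxy-2-methyl-7-(trityloxy)hept-2-enoate | CCOC(=O)/C(C)=C/CC[C@H](OC)COC(c1ccccc1)(c1ccccc1)c1ccccc1 | intermediate
26 | ethyl (S,E)-7-hydroxy-6-methoxy-2-methylhept-2-enoate | CCOC(=O)/C(C)=C/CC[C@H](OC)CO | intermediate
27 | ethyl (S,E)-6-methoxy-2-methyl-7-oxohept-2-enoate | CCOC(=O)/C(C)=C/CC[C@H](OC)C=O | intermediate
28 | (E)-alkenylzirconocene chloride from 21, Zr on C8 (not isolated) | C/C(=C\[C@H](C)[C@@H](O[Si](CC)(CC)CC)[C@@H](OC)C[C@H](C)Cc1cc(Br)ccc1OCOC)[Zr](Cl)(C1C=CC=C1)C1C=CC=C1 | intermediate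
29 | (E)-alkenyl(methyl)zinc, Zn on C8 (not isolated) | C/C(=C\[C@H](C)[C@@H](O[Si](CC)(CC)CC)[C@@H](OC)C[C@H](C)Cc1cc(Br)ccc1OCOC)[Zn]C | intermediate
30 | ethyl (2E,6S,7S,8E,10S,11R,12S,14R)-15-[5-bromo-2-(methoxymethoxy)phenyl]-7-hydroxy-6,12-dimethoxy-2,8,10,14-tetramethyl-11-[(triethylsilyl)oxy]pentadeca-2,8-dienoate | CCOC(=O)/C(C)=C/CC[C@H](OC)[C@@H](O)/C(C)=C/[C@H](C)[C@@H](O[Si](CC)(CC)CC)[C@@H](OC)C[C@H](C)Cc1cc(Br)ccc1OCOC | intermediate
31 | (2E,6S,7S,8E,10S,11R,12S,14R)-15-[5-bromo-2-(methoxymethoxy)phenyl]-7-hydroxy-6,12-dimethoxy-2,8,10,14-tetramethyl-11-[(triethylsilyl)oxy]pentadeca-2,8-dienamide | NC(=O)/C(C)=C/CC[C@H](OC)[C@@H](O)/C(C)=C/[C@H](C)[C@@H](O[Si](CC)(CC)CC)[C@@H](OC)C[C@H](C)Cc1cc(Br)ccc1OCOC | intermediate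
32 | ansa-lactam with free 7-OH, 11-O-triethylsilyl, 17-O-methoxymethyl (6S,7S,10S,11R,12S,14R; 2E,8E) | CO[C@H]1C[C@H](C)Cc2cc(ccc2OCOC)NC(=O)/C(C)=C/CC[C@H](OC)[C@@H](O)/C(C)=C/[C@H](C)[C@H]1O[Si](CC)(CC)CC | intermediate
33 | 7-O-[N-(trichloroacetyl)carbamoyl] derivative of 32 (not isolated) | CO[C@H]1C[C@H](C)Cc2cc(ccc2OCOC)NC(=O)/C(C)=C/CC[C@H](OC)[C@@H](OC(=O)NC(=O)C(Cl)(Cl)Cl)/C(C)=C/[C@H](C)[C@H]1O[Si](CC)(CC)CC | intermediate
34 | 11-O-triethylsilyl-17-O-methoxymethyl derivative of the target (7-O-carbamate in place) | CO[C@H]1C[C@H](C)Cc2cc(ccc2OCOC)NC(=O)/C(C)=C/CC[C@H](OC)[C@@H](OC(N)=O)/C(C)=C/[C@H](C)[C@H]1O[Si](CC)(CC)CC | intermediate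
35 | CNP0544610.1 (6S,7S,10S,11R,12S,14R; 2E,8E) | CO[C@H]1C[C@H](C)Cc2cc(ccc2O)NC(=O)/C(C)=C/CC[C@H](OC)[C@@H](OC(N)=O)/C(C)=C/[C@H](C)[C@H]1O | target

**Step count and risks**

Total step count: 22. Longest linear sequence: 18 steps (steps 1–13, then 18–22, from 1); the east branch (steps 14–17) is 4 steps from 4.

Origin of the stereocentres: C6 and C12 are the stereocentre of bought lactone 4; C14 comes from step 3, C10 and C11 from step 9, and C7 from step 18, each under substrate control.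

The three steps most likely to fail:

Step 20 (the proposed new ring closure). Possible failures are protodebromination, oligomerisation, slow oxidative addition into the electron-rich aryl bromide, or competing O-arylation at C7. The fallback sets out from 30 and comes back at 32, and closes the ring at the C1–N amide bond instead of the N–aryl bond. The aryl bromide of 30 is coupled with benzophenone imine (Pd2(dba)3, Xantphos, Cs2CO3, dioxane, 90 °C) to give the N-(diphenylmethylene)aniline ester F1. Mild transimination (NH2OH·HCl, NaOAc, MeOH) releases the aniline ester F2. Saponification (LiOH, THF/MeOH/H2O) gives the amino acid F3. Macrolactamisation of F3 (BOP-Cl, iPr2NEt, toluene, 85 °C, 1 mM), a standard closure for ansamycin seco-acids, gives 32. Steps 19 and 20 are then not needed.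

Step 18 (fragment coupling that sets C7). Possible failures are incomplete regiocontrol in the hydrozirconation or an insufficient chelate preference at C7. The fallback sets out from 21 (with 27) and comes back at 30, and makes and uses the C8 nucleophile in a different way. Hydrozirconation of 21 followed by iodine gives the isolated (E)-alkenyl iodide F4, which can be purified free of regioisomer. Iodine–magnesium exchange (iPrMgCl·LiCl, THF, 0 °C → rt; the electron-rich aryl bromide does not exchange) gives the alkenylmagnesium chloride F5. Addition of F5 to 27 precomplexed with MgBr2·OEt2 (CH2Cl2, −78 °C) is a classical Cram-chelate Grignard addition and gives 30.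

Step 5 (lactol to methyl via the tosylhydrazone). Possible failures are sluggish hydrazone formation from the lactol or partial epimerisation at C14. The fallback sets out from 6 and comes back at 9, and replaces the hydrazone chemistry by a radical dehalogenation. LiBH4 (THF, 0 °C → rt) reduces 6 to the diol F6. Garegg–Samuelsson iodination (I2, PPh3, imidazole, CH2Cl2, 0 °C) converts only the primary alcohol into the primary iodide F7. Bu3SnH with Et3B/air (toluene, rt; alkyl iodide reacts far faster than the aryl bromide) removes the iodine and gives 9.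

Further compounds
F1 | step 20 | ethyl (2E,6S,7S,8E,10S,11R,12S,14R)-15-[5-[(diphenylmethylene)amino]-2-(methoxymethoxy)phenyl]-7-hydroxy-6,12-dimethoxy-2,8,10,14-tetramethyl-11-[(triethylsilyl)oxy]pentadeca-2,8-dienoate | CCOC(=O)/C(C)=C/CC[C@H](OC)[C@@H](O)/C(C)=C/[C@H](C)[C@@H](O[Si](CC)(CC)CC)[C@@H](OC)C[C@H](C)Cc1cc(N=C(c2ccccc2)c2ccccc2)ccc1OCOC
F2 | step 20 | ethyl (2E,6S,7S,8E,10S,11R,12S,14R)-15-[5-amino-2-(methoxymethoxy)phenyl]-7-hydroxy-6,12-dimethoxy-2,8,10,14-tetramethyl-11-[(triethylsilyl)oxy]pentadeca-2,8-dienoate | CCOC(=O)/C(C)=C/CC[C@H](OC)[C@@H](O)/C(C)=C/[C@H](C)[C@@H](O[Si](CC)(CC)CC)[C@@H](OC)C[C@H](C)Cc1cc(N)ccc1OCOC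
F3 | step 20 | (2E,6S,7S,8E,10S,11R,12S,14R)-15-[5-amino-2-(methoxymethoxy)phenyl]-7-hydroxy-6,12-dimethoxy-2,8,10,14-tetramethyl-11-[(triethylsilyl)oxy]pentadeca-2,8-dienoic acid | OC(=O)/C(C)=C/CC[C@H](OC)[C@@H](O)/C(C)=C/[C@H](C)[C@@H](O[Si](CC)(CC)CC)[C@@H](OC)C[C@H](C)Cc1cc(N)ccc1OCOC
F4 | step 18 | {[(2E,4S,5R,6S,8R)-9-[5-bromo-2-(methoxymethoxy)phenyl]-2-iodo-6-methoxy-4,8-dimethylnon-2-en-5-yl]oxy}triethylsilane | C/C(I)=C\[C@H](C)[C@@H](O[Si](CC)(CC)CC)[C@@H](OC)C[C@H](C)Cc1cc(Br)ccc1OCOC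
F5 | step 18 | alkenylmagnesium chloride from F4 (Mg on C8, same alkene geometry) | C/C([Mg]Cl)=C\[C@H](C)[C@@H](O[Si](CC)(CC)CC)[C@@H](OC)C[C@H](C)Cc1cc(Br)ccc1OCOC
F6 | step 5 | (2R,4S)-2-[5-bromo-2-(methoxymethoxy)benzyl]-5-(trityloxy)pentane-1,4-diol | OC[C@H](Cc1cc(Br)ccc1OCOC)C[C@H](O)COC(c1ccccc1)(c1ccccc1)c1ccccc1
F7 | step 5 | (2S,4R)-4-[5-bromo-2-(methoxymethoxy)benzyl]-5-iodo-1-(trityloxy)pentan-2-ol | IC[C@H](Cc1cc(Br)ccc1OCOC)C[C@H](O)COC(c1ccccc1)(c1ccccc1)c1ccccc1
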